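The earlier runs and the new flask were generated by integration for an exercise; the scatter is artificial.

The reaction was slow: after 60.0 min, Tuesday's run had turned 20.8 % of its substrate into product.

| setting | Monday's | Tuesday's | flask |
|---|---|---|---|
| substrate | 0.010 M | 0.0067 M | 0.010 M |
| salt in the second phase | 1.2 equiv | 1.2 equiv | 1.20 equiv |
| spent carrier | 15 mol% | 15 mol% | 15 mol% |
| impurity | 0.15 mM | 0.15 mM | 0.15 mM |
| remark | the very flask that is asked about, followed so far | run made earlier |  |
| time |  |  | 1.5 h |
| volume of the second phase over the first |  |  | 1.0 |

| run | time / min | product / % | crystals / % |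
|---|---|---|---|
| Monday's | 1.00 | 0 | 0.4 |
| Monday's | 3.00 | 0.4 | 0 |
| Monday's | 6.00 | 1.5 | 0 |
| Monday's | 8.00 | 3.5 | 0 |
| Monday's | 12.0 | 5.5 | 0 |
| Monday's | 15.0 | 7.8 | 0.2 |
| Tuesday's | 4.00 | 0 | 0 |
| Tuesday's | 12.0 | 3.4 | 0 |
| Tuesday's | 20.0 | 5.6 | 0.3 |
| Tuesday's | 30.0 | 10.3 | 0 |
| Tuesday's | 50.0 | 18.0 | 0.5 |
| Tuesday's | 60.0 | 20.8 | 0 |

(each reading ± 0.3 percentage points)

* how much product and crystals together there is at 1.5 h, in percent of the substrate charged
* concentration of product in solution at 1.5 h, in percent of saturation

- for product the crystals are counted in
- in the second phase: salt in the second phase, spent salt in the second phase; everything else is in the first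
- charges count per volume of the first phase; a concentration in a rate is the amount of a species over the volume of its own phase; every rate counts per litre of the first phase
- as a solid, counted per litre of solution: crystals
- what may be going on: spent carrier + salt in the second phase <-> fresh carrier + spent salt in the second phase; substrate + fresh carrier -> product + spent carrier; spent carrier -> spent catalyst A; fresh carrier + impurity -> spent catalyst B; crystals <-> product
- the earlier runs hold the two phases in the same ratio of volumes as the flask asked about

Note for whoever takes over this flask:

1. The flask holds substrate, impurity and spent carrier in the first phase, and salt in the second. Salt turns spent carrier into fresh carrier, and fresh carrier turns substrate into product.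

2. I took this round as steady, with a constant share of the working carrier free as fresh carrier. I assumed that the impurity takes its whole 0.15 mM of carrier out of the round, so I counted the working carrier w as the carrier charged minus that amount. Substrate should then fall in a pseudo-first-order way, with a rate constant proportional to w.

3. The fraction of substrate left is then exp(−κwt), where κ is the working-carrier constant, the log-loss per unit of working carrier times time. Tuesday's last reading gives 4.55 M⁻¹ min⁻¹. Monday's last reading gives 4.01 M⁻¹ min⁻¹, but I kept Tuesday's figure because that run went longer.

4. By 1.5 h I expected 42.4 % of the flask's substrate as product and crystals.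

5. Tuesday's crystal readings showed nothing clear above the scatter, so I put no figure on saturation.

6. Don't change the volume ratio: both runs were read at it.

The forecast said 40 % and 100 %, the second “a loose guess”. The flask gave 41.5 %, at 55.4 % of saturation.

    spent carrier + salt in the second phase ⇌ fresh carrier + spent salt in the second phase (K = 0.470, k = 0.140 M⁻¹ s⁻¹)
    substrate + fresh carrier → product + spent carrier (k = 0.290 M⁻¹ s⁻¹)
    spent carrier → spent catalyst A (k = 5.70 × 10⁻⁵ s⁻¹)
    fresh carrier + impurity → spent catalyst B (k = 390 M⁻¹ s⁻¹)
    crystals ⇌ product, rate k5*(cs5 - [product]) while solid is left; crystals form when [product] > cs5 (solubility = 7.50 mM, k = 0.00430 s⁻¹)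

At 1.50 h in the flask, spent carrier had a half-life of 0.19 h by the forward step with salt, against 3.4 h by the step to spent catalyst A. For the neighbour charged with 0.0060 M, where spent catalyst B stood at 16.7 % of the catalyst charged, κ gave 26.4 % at 1.5 h, and that neighbour held 25.9 % as product and crystals together.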